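The data are simulated with constants of no real substance; scatter was added.

| flask | substrate | gas phase | free catalyst | remark | time |
|---|---|---|---|---|---|
| ash | 0.16 M | 7.7 mM (held) | 0.32 mM | the very flask that is asked about, followed so far |  |
| larch | 0.16 M | 7.7 mM (held) | 0.64 mM | run made earlier |  |
| flask | 0.16 M | 7.7 mM (held) | 0.32 mM |  | 6.0 d |

| run | time / d | product / % | substrate / % |
|---|---|---|---|
| ash | 0.833 | 51.4 | 49.1 |
| ash | 1.67 | 66.6 | 32.3 |
| ash | 2.50 | 75.7 | 25.1 |
| ash | 3.00 | 78.3 | 22.0 |
| larch | 1.67 | 74.4 | 24.4 |
| larch | 3.00 | 82.6 | 18.1 |
| larch | 5.00 | 87.4 | 12.3 |
| larch | 6.00 | 89.1 | 11.7 |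

(readings scatter by 0.5 percentage points)

- the earlier runs were read with a standard deviation of 0.5 percentage points
- at the start none of the gas phase is in solution

- north: doubling the saturation concentration of gas phase, all else as stated
- east: doubling the amount of free catalyst, all else as stated
- west: doubling the transfer coefficient of the gas phase, all else as stated

1. amount of product at 6.0 d, in percent of the substrate charged
2. the change that raises the amount of product at 6.0 d, in percent of the substrate charged most ("none" if none brings more than 2 percentage points) (north / east / west / none)
3. amount of product at 6.0 d, in percent of the substrate charged, after west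

- The ash flask cannot have been a constant pseudo-first-order decay: ln of its substrate fell at 0.500 d⁻¹ between the first two readings, but at the slower 0.264 d⁻¹ between the last two.
- So I plotted ln s against ln t, with s the fraction of substrate left and t the time. The larch flask's readings at 3.00 d and 6.00 d gave a downward slope of size 0.629, and I called this reading n, the tail exponent, which makes n/t the specific rate at time t on such a line.
- The ash flask, with half the catalyst of larch, read 0.656, so I carried the larch n over to ash.
- I reckoned two extremes for the ash flask at 6.0 d. Setting the specific rate to zero from 3.00 d held product in my reckoning at the 78.3 % of that reading. Freezing the specific rate at n/t of that reading put substrate at 11.7 % and so product at 88.3 %, taking the two to sum to about 100, as they did in the ash readings.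
- The ash readings showed a specific rate that was falling but still above zero, so I placed the ash flask between these extremes. My power law put its substrate at 14.2 % and its product at 85.8 %.
- The forecast, a separate reckoning, gave 85.3 % (83.5 % to 87 %), north as best, and 86.8 % (85 % to 89.5 %) after west, reasoning that doubling catalyst “speeds things up only about 1.5-fold”.
- The ash flask gave 85.5 %. North was best, gaining 10 percentage points against 2.7 points for east and 1.2 points for west, and west reached 86.8 %.

    gas phase ⇌ dissolved gas, rate k1*(csat - [dissolved gas]) (kL = 2.30 h⁻¹)
    substrate + dissolved gas + free catalyst ⇌ free catalyst + product (K = 1700 L mol⁻¹, k = 36000 L² mol⁻² h⁻¹)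
    2 free catalyst → spent catalyst (k = 130 L mol⁻¹ h⁻¹)

- Two things together held the ash flask short: the path to spent catalyst, without which product stood at 92.9 % against 85.5 %, and the hour of reading, since ten times later gave 92.3 %. Free catalyst in the ash flask went from 14.3 % at 3.00 d to 7.70 % at 6.00 d, about half, as my reckoned n/t went from 0.210 d⁻¹ to 0.105 d⁻¹.
- For the neighbour flask, the same charge read at 40 h, n gave substrate 31.9 % and product 68.1 %; the computed neighbour held 67.8 %.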